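Everything rests on cutting ring B at C4–C5 and C10–CH3 (labdane numbering). A chiral copper-catalysed conjugate reverse prenylation of an achiral, freshly prepared cyclohexenone ester (methyl 6-oxocyclohex-1-ene-1-carboxylate), followed in the same flask by enolate methylation, joins three components and creates both ring-fusion stereocentres. The step exploits the contiguous quaternary C4, tertiary C5 and quaternary C10 of the target, whose C10 methyl lies on the face of ring B opposite to C4. The ester carbon C1 is thereby left cis to the vinyl-bearing C4 arm, so ring A can only close cis-fused (C1–C2, McMurry). The C9 ketone then carries the C8 methyl and, through its enol triflate, the side chain.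

Key step: step 2

Remark (numbering): the core is numbered as a labdane – C1 to C3 and C4 (CMe2) in ring A, C5 (ring-fusion CH), C6, C7, C8 (methyl-bearing), C9 and C10 (ring-fusion CMe) in ring B – and the side chain runs from C9 through C11, C12, C13 (bearing CH2OH), C14, C15, C16 to the butenolide; the target is (5R,10S), cis-fused, with C12 cis to C15 across C13=C14 and an E C15=C16 bond.

Assumption: the facial preference of the copper catalyst with the prenylsilane is taken to parallel that with simple allylsilanes and the ligand antipode is chosen on that basis (both antipodes are catalogue items); 4-(bromomethyl)furan-2(5H)-one is taken to be a catalogue compound.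

Step 1
Reactants: 1 methyl 2-oxocyclohexane-1-carboxylate
Product: 4 methyl 6-oxocyclohex-1-ene-1-carboxylate, via selenide 2 (not isolated), via selenoxide 3 (not isolated)
Conditions: PhSeCl, pyridine, CH2Cl2, 0 °C; then 30% H2O2, 0 °C → rt; cold dilute-acid wash, used at once
Reagents that add atoms: none
Why: α-Selenenylation of the enolised β-keto ester followed by oxidation and syn selenoxide elimination, which can only take up a ring hydrogen, should deliver the endocyclic enone ester, which is sensitive and is therefore carried forward crude on the same day.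

Step 2
Reactants: 4 methyl 6-oxocyclohex-1-ene-1-carboxylate; 5 prenyltrimethylsilane; 6 iodomethane
Product: 8 methyl (1S,2R)-1-methyl-2-(2-methylbut-3-en-2-yl)-6-oxocyclohexane-1-carboxylate, via silyl enol ether 7 (not isolated)
Conditions: Cu(OTf)2 (10 mol %), (S,S)-t-Bu-box [2,2′-(propane-2,2-diyl)bis((4S)-4-tert-butyl-4,5-dihydrooxazole)] (11 mol %), 5 (2 equiv), 4 Å MS, CH2Cl2, −78 → 0 °C; then Cs2CO3, 6, DMF, 0 °C → rt
Reagents that add atoms: none
Why: Proposed new method: divalent copper held by the C2-symmetric bis(oxazoline) binds the ketone and ester oxygens of 4 in a two-point chelate, bond formation to C5 takes place at the dimethyl-substituted terminus of the silane in an open SE2′ transition state, the β-silyl cation passes its silicon to the enolate oxygen to give 7 and release the catalyst, and carbonate then cleaves the O–Si bond so that the cesium enolate is C-methylated by 6. The closest known reaction type is the Cu(OTf)2–bis(oxazoline)-catalysed enantioselective Hosomi–Sakurai conjugate allylation of cyclic 2-alkoxycarbonyl enones with allyl- and 2-substituted allylsilanes followed by β-keto ester alkylation, together with the TiCl4-promoted addition of prenylsilanes to enones through their substituted terminus; what is new is a γ,γ-disubstituted silane, which builds quaternary C4, inside the chiral copper manifold. The step forms no ring. C5 (R) is fixed by the chiral chelate, which leaves one face of the planar bound acceptor open (ligand antipode chosen accordingly), and C10 (S) by the substrate, because methyl enters the enolate from the less hindered face away from the tert-alkyl group on C5, which places the ester carbon C1 cis to C4. The step needs γ- rather than α-attack of the silane, secured by the SE2′ pathway, conjugate rather than carbonyl addition, secured by the chelated doubly activated acceptor, and C- rather than O-methylation, favoured by the soft electrophile.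

Step 3
Reactants: 8 methyl (1S,2R)-1-methyl-2-(2-methylbut-3-en-2-yl)-6-oxocyclohexane-1-carboxylate
Product: 9 methyl (6S,7R)-6-methyl-7-(2-methylbut-3-en-2-yl)-1,4-dioxaspiro[4.5]decane-6-carboxylate
Conditions: HOCH2CH2OH, p-TsOH·H2O (cat.), benzene, reflux, azeotropic removal of water
Reagents that add atoms: ethane-1,2-diol, OCCO
Why: Acid-catalysed ketalisation of the only ketone (C9) masks it against the borane, LiAlH4 and low-valent titanium used next, while the quaternary ester and the monosubstituted alkene should be inert to catalytic sulfonic acid.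

Step 4
Reactants: 9 methyl (6S,7R)-6-methyl-7-(2-methylbut-3-en-2-yl)-1,4-dioxaspiro[4.5]decane-6-carboxylate
Product: 11 methyl (6S,7R)-7-(4-hydroxy-2-methylbutan-2-yl)-6-methyl-1,4-dioxaspiro[4.5]decane-6-carboxylate, via B-alkylborane 10 (not isolated)
Conditions: 9-BBN, THF, 0 °C → rt; then 3 M NaOH, 30% H2O2, 0 °C → rt
Reagents that add atoms: hydrogen peroxide, OO
Why: Hydroboration–oxidation places boron, then oxygen, on the terminal carbon (C2) of the monosubstituted alkene for steric reasons, and the hindered ester and the ketal do not react with 9-BBN or with cold alkaline peroxide.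

Step 5
Reactants: 11 methyl (6S,7R)-7-(4-hydroxy-2-methylbutan-2-yl)-6-methyl-1,4-dioxaspiro[4.5]decane-6-carboxylate
Product: 12 3-[(6R,7R)-6-(hydroxymethyl)-6-methyl-1,4-dioxaspiro[4.5]decan-7-yl]-3-methylbutan-1-ol
Conditions: LiAlH4, THF, 0 °C → reflux
Reagents that add atoms: none
Why: Hydride reduction of the neopentyl methyl ester with LiAlH4 gives the C1 primary alcohol without touching the dioxolane or either stereocentre (the C10 descriptor changes only because substituent priorities change).

Step 6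
Reactants: 12 3-[(6R,7R)-6-(hydroxymethyl)-6-methyl-1,4-dioxaspiro[4.5]decan-7-yl]-3-methylbutan-1-ol
Product: 13 (6R,7R)-6-methyl-7-(2-methyl-4-oxobutan-2-yl)-1,4-dioxaspiro[4.5]decane-6-carbaldehyde
Conditions: (COCl)2, DMSO, CH2Cl2, −78 °C; Et3N, −78 → 0 °C
Reagents that add atoms: none
Why: Swern oxidation converts both primary alcohols to aldehydes under cold, non-acidic conditions that spare the ketal, C10 being quaternary so that nothing can epimerise, and the dialdehyde is used without chromatography to forestall aldol reaction.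

Step 7
Reactants: 13 (6R,7R)-6-methyl-7-(2-methyl-4-oxobutan-2-yl)-1,4-dioxaspiro[4.5]decane-6-carbaldehyde
Product: 14 (4'aR,8'aS)-5',5',8'a-trimethyl-3',4',4'a,5',6',8'a-hexahydro-2'H-spiro[[1,3]dioxolane-2,1'-naphthalene] (C1=C2 alkene, C9 dioxolane, cis-fused)
Conditions: TiCl3(DME)1.5, Zn–Cu couple, DME, reflux, slow addition of 13
Reagents that add atoms: none
Why: Intramolecular McMurry coupling of the 1,6-dialdehyde by low-valent titanium forms the C1=C2 bond and closes six-membered ring A with loss of both oxygens, the fusion being necessarily cis because the two aldehyde arms were fixed cis on ring B in step 2, and acetals are tolerated by this reagent.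

Step 8
Reactants: 14 (4'aR,8'aS)-5',5',8'a-trimethyl-3',4',4'a,5',6',8'a-hexahydro-2'H-spiro[[1,3]dioxolane-2,1'-naphthalene]
Product: 16 (4aR,8aS)-5,5,8a-trimethyloctahydronaphthalen-1(2H)-one, via saturated ketal 15 (not isolated)
Conditions: H2 (1 atm), Pd/C, EtOAc, rt; filter; then 2 M HCl, THF, 40 °C
Reagents that add atoms: water, O
Why: Catalytic hydrogenation saturates the disubstituted ring A alkene and acid hydrolysis of the dioxolane then frees the C9 ketone, neither C5 (β to the carbonyl) nor quaternary C10 being epimerisable.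

Step 9
Reactants: 16 (4aR,8aS)-5,5,8a-trimethyloctahydronaphthalen-1(2H)-one; 6 iodomethane
Product: 18 (4aR,8aS)-2,5,5,8a-tetramethyloctahydronaphthalen-1(2H)-one (both C2 epimers), via lithium enolate 17 (not isolated)
Conditions: LiN(i-Pr)2, THF, −78 °C; 6, −78 → 0 °C
Reagents that add atoms: none
Why: Enolate alkylation can occur only at C8 because C10 is quaternary, and the configuration of the new C8 stereocentre is immaterial since this carbon becomes sp2 in the next step.

Step 10
Reactants: 18 (4aR,8aS)-2,5,5,8a-tetramethyloctahydronaphthalen-1(2H)-one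
Product: 20 (4aR,8aS)-2,5,5,8a-tetramethyl-3,4,4a,5,6,7,8,8a-octahydronaphthalen-1-yl trifluoromethanesulfonate, via potassium enolate 19 (not isolated)
Conditions: KN(SiMe3)2, THF, −78 → 0 °C; PhNTf2, −78 °C → rt
Reagents that add atoms: N-phenylbis(trifluoromethanesulfonimide), O=S(=O)(N(c1ccccc1)S(=O)(=O)C(F)(F)F)C(F)(F)F
Why: Enol triflate formation is regiochemically unambiguous because the single remaining α-hydrogen sits on C8, so O-sulfonylation of the tetrasubstituted enolate fixes the C8=C9 double bond of the target.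

Step 11
Reactants: 20 (4aR,8aS)-2,5,5,8a-tetramethyl-3,4,4a,5,6,7,8,8a-octahydronaphthalen-1-yl trifluoromethanesulfonate; 21 tributyl(ethenyl)stannane
Product: 22 (4aR,8aS)-1-ethenyl-2,5,5,8a-tetramethyl-3,4,4a,5,6,7,8,8a-octahydronaphthalene
Conditions: Pd(PPh3)4 (5 mol %), LiCl, THF, reflux
Reagents that add atoms: none
Why: Stille coupling of a hindered cyclohexenyl triflate with a vinylstannane in the presence of chloride, catalysed by zerovalent palladium, is well established and installs C11 and C12 as a vinyl group on C9.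

Step 12
Reactants: 23 but-2-yne-1,4-diol
Product: 24 4-{[tert-butyl(dimethyl)silyl]oxy}but-2-yn-1-ol
Conditions: TBSCl (1 equiv), imidazole, 23 (4 equiv), DMF, 0 °C → rt
Reagents that add atoms: tert-butyl(chloro)dimethylsilane, CC(C)(C)[Si](C)(C)Cl
Why: Silylation of a symmetrical diol used in excess gives mainly the mono-silyl ether, and the water-soluble surplus diol is washed out.

Step 13
Reactants: 24 4-{[tert-butyl(dimethyl)silyl]oxy}but-2-yn-1-ol
Product: 26 (2Z)-4-{[tert-butyl(dimethyl)silyl]oxy}-3-iodobut-2-en-1-ol, via vinylalanate 25 (not isolated)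
Conditions: NaAlH2(OCH2CH2OMe)2, THF, 0 °C → rt; then EtOAc, I2, −78 → 0 °C
Reagents that add atoms: iodine, [I][I]
Why: Hydroxyl-directed trans-hydroalumination of the propargylic alcohol places aluminium on the carbon remote from the free hydroxyl within a five-membered chelate, and iodinolysis of the C–Al bond with retention therefore gives the Z-iodide in which iodine is cis to the CH2OH group.

Step 14
Reactants: 22 (4aR,8aS)-1-ethenyl-2,5,5,8a-tetramethyl-3,4,4a,5,6,7,8,8a-octahydronaphthalene; 26 (2Z)-4-{[tert-butyl(dimethyl)silyl]oxy}-3-iodobut-2-en-1-ol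
Product: 28 (2E)-3-({[tert-butyl(dimethyl)silyl]oxy}methyl)-5-[(4aR,8aS)-2,5,5,8a-tetramethyl-3,4,4a,5,6,7,8,8a-octahydronaphthalen-1-yl]pent-2-en-1-ol, via B-alkylborane 27 (not isolated)
Conditions: 9-BBN, THF, 0 °C → rt; then H2O, Cs2CO3, 26, PdCl2(dppf) (5 mol %), AsPh3, DMF, rt
Reagents that add atoms: none
Why: 9-BBN hydroborates only the monosubstituted vinyl group of the diene at terminal C12 (the tetrasubstituted ring alkene is inert), and B-alkyl Suzuki–Miyaura coupling with the alkenyl iodide proceeds with retention, so that C12 ends cis to C15 and the C13=C14 geometry of the target is set, the free hydroxyl being tolerated.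

Step 15
Reactants: 28 (2E)-3-({[tert-butyl(dimethyl)silyl]oxy}methyl)-5-[(4aR,8aS)-2,5,5,8a-tetramethyl-3,4,4a,5,6,7,8,8a-octahydronaphthalen-1-yl]pent-2-en-1-ol
Product: 29 (2E)-3-({[tert-butyl(dimethyl)silyl]oxy}methyl)-5-[(4aR,8aS)-2,5,5,8a-tetramethyl-3,4,4a,5,6,7,8,8a-octahydronaphthalen-1-yl]pent-2-enal
Conditions: MnO2, CH2Cl2, rt
Reagents that add atoms: none
Why: Manganese dioxide oxidation is selective for the allylic primary alcohol and is mild enough to preserve the geometry of the trisubstituted alkene and the silyl ether.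

Step 16
Reactants: 30 4-(bromomethyl)furan-2(5H)-one
Product: 31 diethyl [(5-oxo-2,5-dihydrofuran-3-yl)methyl]phosphonate
Conditions: P(OEt)3, toluene, 110 °C
Reagents that add atoms: triethyl phosphite, CCOP(OCC)OCC
Why: Michaelis–Arbuzov reaction of the reactive allylic bromide with the phosphite gives the phosphonate with loss of bromoethane.

Step 17
Reactants: 29 (2E)-3-({[tert-butyl(dimethyl)silyl]oxy}methyl)-5-[(4aR,8aS)-2,5,5,8a-tetramethyl-3,4,4a,5,6,7,8,8a-octahydronaphthalen-1-yl]pent-2-enal; 31 diethyl [(5-oxo-2,5-dihydrofuran-3-yl)methyl]phosphonate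
Product: 33 4-[(1E,3E)-4-({[tert-butyl(dimethyl)silyl]oxy}methyl)-6-[(4aR,8aS)-2,5,5,8a-tetramethyl-3,4,4a,5,6,7,8,8a-octahydronaphthalen-1-yl]hexa-1,3-dien-1-yl]furan-2(5H)-one, via phosphonate anion 32 (not isolated)
Conditions: LiN(SiMe3)2, THF, −78 °C; then 29, −78 → 0 °C
Reagents that add atoms: none
Why: Horner–Wadsworth–Emmons olefination with a vinylogously stabilised phosphonate anion, which reacts at the carbon next to phosphorus as 4-phosphonocrotonates do, should give the new C15=C16 double bond with the E geometry usual for stabilised phosphonates.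

Step 18
Reactants: 33 4-[(1E,3E)-4-({[tert-butyl(dimethyl)silyl]oxy}methyl)-6-[(4aR,8aS)-2,5,5,8a-tetramethyl-3,4,4a,5,6,7,8,8a-octahydronaphthalen-1-yl]hexa-1,3-dien-1-yl]furan-2(5H)-one
Product: 34 4-[(1E,3E)-4-(hydroxymethyl)-6-[(4aR,8aS)-2,5,5,8a-tetramethyl-3,4,4a,5,6,7,8,8a-octahydronaphthalen-1-yl]hexa-1,3-dien-1-yl]furan-2(5H)-one (target, CNP0232848.3)
Conditions: HF·pyridine, pyridine, THF, 0 °C → rt
Reagents that add atoms: none
Why: Fluoride-mediated cleavage of the primary silyl ether under buffered, non-basic conditions frees the C13 hydroxymethyl group without opening or deconjugating the butenolide.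

Compound list
1 | methyl 2-oxocyclohexane-1-carboxylate | COC(=O)C1CCCCC1=O | starting material
2 | methyl 2-oxo-1-(phenylselanyl)cyclohexane-1-carboxylate (racemic) | COC(=O)C1([Se]c2ccccc2)CCCCC1=O | intermediate
3 | methyl 2-oxo-1-(phenylseleninyl)cyclohexane-1-carboxylate (selenoxide) | COC(=O)C1([Se](=O)c2ccccc2)CCCCC1=O | intermediate
4 | methyl 6-oxocyclohex-1-ene-1-carboxylate | COC(=O)C1=CCCCC1=O | intermediate
5 | trimethyl(3-methylbut-2-en-1-yl)silane (prenyltrimethylsilane) | CC(C)=CC[Si](C)(C)C | starting material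
6 | iodomethane | CI | starting material
7 | methyl (6R)-6-(2-methylbut-3-en-2-yl)-2-[(trimethylsilyl)oxy]cyclohex-1-ene-1-carboxylate | C[Si](C)(C)OC1=C(C(=O)OC)[C@@H](C(C)(C)C=C)CCC1 | intermediate
8 | methyl (1S,2R)-1-methyl-2-(2-methylbut-3-en-2-yl)-6-oxocyclohexane-1-carboxylate | O=C1CCC[C@H](C(C)(C)C=C)[C@]1(C)C(=O)OC | intermediate
9 | methyl (6S,7R)-6-methyl-7-(2-methylbut-3-en-2-yl)-1,4-dioxaspiro[4.5]decane-6-carboxylate | O1CCOC12CCC[C@H](C(C)(C)C=C)[C@]2(C)C(=O)OC | intermediate
10 | methyl (6S,7R)-7-[4-(9-borabicyclo[3.3.1]nonan-9-yl)-2-methylbutan-2-yl]-6-methyl-1,4-dioxaspiro[4.5]decane-6-carboxylate | O1CCOC12CCC[C@H](C(C)(C)CCB3C4CCCC3CCC4)[C@]2(C)C(=O)OC | intermediate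
11 | methyl (6S,7R)-7-(4-hydroxy-2-methylbutan-2-yl)-6-methyl-1,4-dioxaspiro[4.5]decane-6-carboxylate | O1CCOC12CCC[C@H](C(C)(C)CCO)[C@]2(C)C(=O)OC | intermediate
12 | 3-[(6R,7R)-6-(hydroxymethyl)-6-methyl-1,4-dioxaspiro[4.5]decan-7-yl]-3-methylbutan-1-ol | O1CCOC12CCC[C@H](C(C)(C)CCO)[C@]2(C)CO | intermediate
13 | (6R,7R)-6-methyl-7-(2-methyl-4-oxobutan-2-yl)-1,4-dioxaspiro[4.5]decane-6-carbaldehyde | O1CCOC12CCC[C@H](C(C)(C)CC=O)[C@]2(C)C=O | intermediate
14 | (4'aR,8'aS)-5',5',8'a-trimethyl-3',4',4'a,5',6',8'a-hexahydro-2'H-spiro[[1,3]dioxolane-2,1'-naphthalene] (cis-fused, C1=C2 alkene) | O1CCOC12[C@@]3(C)C=CCC(C)(C)[C@H]3CCC2 | intermediate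
15 | (4'aR,8'aS)-5',5',8'a-trimethyloctahydro-2'H-spiro[[1,3]dioxolane-2,1'-naphthalene] | O1CCOC12[C@@]3(C)CCCC(C)(C)[C@H]3CCC2 | intermediate
16 | (4aR,8aS)-5,5,8a-trimethyloctahydronaphthalen-1(2H)-one (cis-fused) | O=C1[C@@]2(C)CCCC(C)(C)[C@H]2CCC1 | intermediate
17 | lithium (4aR,8aS)-5,5,8a-trimethyl-3,4,4a,5,6,7,8,8a-octahydronaphthalen-1-olate | C1=C([O-])[C@@]2(C)CCCC(C)(C)[C@H]2CC1.[Li+] | intermediate
18 | (4aR,8aS)-2,5,5,8a-tetramethyloctahydronaphthalen-1(2H)-one (both C2 epimers) | CC1C(=O)[C@@]2(C)CCCC(C)(C)[C@H]2CC1 | intermediate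
19 | potassium (4aR,8aS)-2,5,5,8a-tetramethyl-3,4,4a,5,6,7,8,8a-octahydronaphthalen-1-olate | CC1=C([O-])[C@@]2(C)CCCC(C)(C)[C@H]2CC1.[K+] | intermediate
20 | (4aR,8aS)-2,5,5,8a-tetramethyl-3,4,4a,5,6,7,8,8a-octahydronaphthalen-1-yl trifluoromethanesulfonate | CC1=C(OS(=O)(=O)C(F)(F)F)[C@@]2(C)CCCC(C)(C)[C@H]2CC1 | intermediate
21 | tributyl(ethenyl)stannane | C=C[Sn](CCCC)(CCCC)CCCC | starting material
22 | (4aR,8aS)-1-ethenyl-2,5,5,8a-tetramethyl-3,4,4a,5,6,7,8,8a-octahydronaphthalene | CC1=C(C=C)[C@@]2(C)CCCC(C)(C)[C@H]2CC1 | intermediate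
23 | but-2-yne-1,4-diol | OCC#CCO | starting material
24 | 4-{[tert-butyl(dimethyl)silyl]oxy}but-2-yn-1-ol | OCC#CCO[Si](C)(C)C(C)(C)C | intermediate
25 | sodium 3-({[tert-butyl(dimethyl)silyl]oxy}methyl)-2,2-bis(2-methoxyethoxy)-2,5-dihydro-1,2-oxaaluminol-2-uide (cyclic vinylalanate) | [Na+].COCCO[Al-]1(OCCOC)OCC=C1CO[Si](C)(C)C(C)(C)C | intermediate
26 | (2Z)-4-{[tert-butyl(dimethyl)silyl]oxy}-3-iodobut-2-en-1-ol | OC/C=C(\I)CO[Si](C)(C)C(C)(C)C | intermediate
27 | 9-{2-[(4aR,8aS)-2,5,5,8a-tetramethyl-3,4,4a,5,6,7,8,8a-octahydronaphthalen-1-yl]ethyl}-9-borabicyclo[3.3.1]nonane | CC1=C(CCB3C4CCCC3CCC4)[C@@]2(C)CCCC(C)(C)[C@H]2CC1 | intermediate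
28 | (2E)-3-({[tert-butyl(dimethyl)silyl]oxy}methyl)-5-[(4aR,8aS)-2,5,5,8a-tetramethyl-3,4,4a,5,6,7,8,8a-octahydronaphthalen-1-yl]pent-2-en-1-ol | CC1=C(CC/C(=C\CO)CO[Si](C)(C)C(C)(C)C)[C@@]2(C)CCCC(C)(C)[C@H]2CC1 | intermediate
29 | (2E)-3-({[tert-butyl(dimethyl)silyl]oxy}methyl)-5-[(4aR,8aS)-2,5,5,8a-tetramethyl-3,4,4a,5,6,7,8,8a-octahydronaphthalen-1-yl]pent-2-enal | CC1=C(CC/C(=C\C=O)CO[Si](C)(C)C(C)(C)C)[C@@]2(C)CCCC(C)(C)[C@H]2CC1 | intermediate
30 | 4-(bromomethyl)furan-2(5H)-one | BrCC1=CC(=O)OC1 | starting material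
31 | diethyl [(5-oxo-2,5-dihydrofuran-3-yl)methyl]phosphonate | CCOP(=O)(CC1=CC(=O)OC1)OCC | intermediate
32 | lithium salt of the carbanion of 31 (deprotonated at the carbon next to phosphorus) | [Li+].CCOP(=O)([CH-]C1=CC(=O)OC1)OCC | intermediate
33 | 4-[(1E,3E)-4-({[tert-butyl(dimethyl)silyl]oxy}methyl)-6-[(4aR,8aS)-2,5,5,8a-tetramethyl-3,4,4a,5,6,7,8,8a-octahydronaphthalen-1-yl]hexa-1,3-dien-1-yl]furan-2(5H)-one | CC1=C(CC/C(=C\C=C\C2=CC(=O)OC2)CO[Si](C)(C)C(C)(C)C)[C@@]2(C)CCCC(C)(C)[C@H]2CC1 | intermediate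
34 | 4-[(1E,3E)-4-(hydroxymethyl)-6-[(4aR,8aS)-2,5,5,8a-tetramethyl-3,4,4a,5,6,7,8,8a-octahydronaphthalen-1-yl]hexa-1,3-dien-1-yl]furan-2(5H)-one | CC1=C(CC/C(=C\C=C\C2=CC(=O)OC2)CO)[C@@]2(C)CCCC(C)(C)[C@H]2CC1 | target

Total step count: 18. Longest linear sequence: 15 steps (steps 1 to 11, 14, 15, 17 and 18).

Steps most likely to fail

1. Step 2 (new method). Bond formation between C5 and the fully substituted terminus of the silane may be slow inside the chiral pocket. The result would be low conversion, poor facial selectivity, protodesilylation of the silane, or decay of the sensitive enone ester while it waits. The fallback uses known chemistry, sets out from 4 and comes back at 8. Compound 4 and silane 5 are combined with stoichiometric TiCl4 in CH2Cl2 at −78 °C, the classical Hosomi–Sakurai conjugate addition in which prenylsilanes react through the substituted terminus, to give racemic methyl 2-(2-methylbut-3-en-2-yl)-6-oxocyclohexane-1-carboxylate F1. Methylation (K2CO3, 6, acetone) on the face away from the C5 group gives the racemic keto ester, racemic methyl (1S*,2R*)-1-methyl-2-(2-methylbut-3-en-2-yl)-6-oxocyclohexane-1-carboxylate F2. Ketalisation of the racemate with (2R,3R)-butane-2,3-diol (p-TsOH, benzene, reflux) gives two diastereomers: methyl (2R,3R,6S,7R)-2,3,6-trimethyl-7-(2-methylbut-3-en-2-yl)-1,4-dioxaspiro[4.5]decane-6-carboxylate F3 and methyl (2R,3R,6R,7S)-2,3,6-trimethyl-7-(2-methylbut-3-en-2-yl)-1,4-dioxaspiro[4.5]decane-6-carboxylate F4. These are separated by chromatography or crystallisation, and hydrolysis of F3 (2 M HCl, THF) returns enantiopure 8. Stereocontrol then rests on classical resolution instead of asymmetric catalysis.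

2. Step 7. The dialdehyde may couple intermolecularly, stop at the pinacol stage, undergo aldol condensation before it reaches the titanium surface, or suffer Lewis-acid opening of the ketal. The fallback sets out from 11 and comes back at 15. Alcohol 11 is converted (I2, PPh3, imidazole, CH2Cl2) to methyl (6S,7R)-7-(4-iodo-2-methylbutan-2-yl)-6-methyl-1,4-dioxaspiro[4.5]decane-6-carboxylate F5. Iodine–lithium exchange with t-BuLi (2.2 equiv, Et2O–pentane, −78 °C → rt) and intramolecular acyl substitution at the ester close ring A through the same C1–C2 bond as the C1 ketone, (4'aR,8'aR)-5',5',8'a-trimethylhexahydro-2'H-spiro[[1,3]dioxolane-2,1'-naphthalen]-8'(8'aH)-one F6. Wolff–Kishner reduction (N2H4·H2O, KOH, diethylene glycol, 130 → 200 °C) through (4'aR,8'aR)-8'-hydrazinylidene-5',5',8'a-trimethyloctahydro-2'H-spiro[[1,3]dioxolane-2,1'-naphthalene] F7 removes the C1 oxygen and gives 15, which then needs only the acid hydrolysis of step 8. Ring A is closed by carbanion acylation instead of reductive carbonyl coupling.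

3. Step 17. Geometric purity may erode (an E/Z mixture at C15=C16, or isomerisation of C13=C14 through the enal), or the base may degrade the butenolide. The fallback sets out from 29 and comes back at 33. Takai-type chromium-mediated olefination of 29 with Cl2CHBpin (CrCl2, LiI, THF, rt) gives the E-alkenylboronate, 2-[(1E,3E)-4-({[tert-butyl(dimethyl)silyl]oxy}methyl)-6-[(4aR,8aS)-2,5,5,8a-tetramethyl-3,4,4a,5,6,7,8,8a-octahydronaphthalen-1-yl]hexa-1,3-dien-1-yl]-4,4,5,5-tetramethyl-1,3,2-dioxaborolane F8. Suzuki–Miyaura coupling with commercial 4-bromofuran-2(5H)-one (PdCl2(dppf), KF, THF/H2O, rt) then attaches the lactone ring at C16 to give 33. The C16–butenolide bond is made by cross-coupling instead of carbonyl olefination, with no strong base near the lactone.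

Further compounds
F1 | step 2 | methyl 2-(2-methylbut-3-en-2-yl)-6-oxocyclohexane-1-carboxylate (racemic) | COC(=O)C1C(=O)CCCC1C(C)(C)C=C
F2 | step 2 | racemic methyl (1S*,2R*)-1-methyl-2-(2-methylbut-3-en-2-yl)-6-oxocyclohexane-1-carboxylate (both enantiomers) | O=C1CCC[C@H](C(C)(C)C=C)[C@]1(C)C(=O)OC.O=C1CCC[C@@H](C(C)(C)C=C)[C@@]1(C)C(=O)OC
F3 | step 2 | methyl (2R,3R,6S,7R)-2,3,6-trimethyl-7-(2-methylbut-3-en-2-yl)-1,4-dioxaspiro[4.5]decane-6-carboxylate | C[C@H]1OC2(CCC[C@H](C(C)(C)C=C)[C@]2(C)C(=O)OC)O[C@@H]1C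
F4 | step 2 | methyl (2R,3R,6R,7S)-2,3,6-trimethyl-7-(2-methylbut-3-en-2-yl)-1,4-dioxaspiro[4.5]decane-6-carboxylate (unwanted diastereomer) | C[C@H]1OC2(CCC[C@@H](C(C)(C)C=C)[C@@]2(C)C(=O)OC)O[C@@H]1C
F5 | step 7 | methyl (6S,7R)-7-(4-iodo-2-methylbutan-2-yl)-6-methyl-1,4-dioxaspiro[4.5]decane-6-carboxylate | O1CCOC12CCC[C@H](C(C)(C)CCI)[C@]2(C)C(=O)OC
F6 | step 7 | (4'aR,8'aR)-5',5',8'a-trimethylhexahydro-2'H-spiro[[1,3]dioxolane-2,1'-naphthalen]-8'(8'aH)-one | O1CCOC12[C@@]3(C)C(=O)CCC(C)(C)[C@H]3CCC2
F7 | step 7 | (4'aR,8'aR)-8'-hydrazinylidene-5',5',8'a-trimethyloctahydro-2'H-spiro[[1,3]dioxolane-2,1'-naphthalene] | O1CCOC12[C@@]3(C)C(=NN)CCC(C)(C)[C@H]3CCC2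
F8 | step 17 | 2-[(1E,3E)-4-({[tert-butyl(dimethyl)silyl]oxy}methyl)-6-[(4aR,8aS)-2,5,5,8a-tetramethyl-3,4,4a,5,6,7,8,8a-octahydronaphthalen-1-yl]hexa-1,3-dien-1-yl]-4,4,5,5-tetramethyl-1,3,2-dioxaborolane | CC1=C(CC/C(=C\C=C\B3OC(C)(C)C(C)(C)O3)CO[Si](C)(C)C(C)(C)C)[C@@]2(C)CCCC(C)(C)[C@H]2CC1
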